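At early times the target barely shows: the spring run reads 0% at 4.00 min, then it climbs. Here is what you have and what is asked.

| flask | substrate | reagent | remark | time |
|---|---|---|---|---|
| spring | 0.050 M | 1 equiv | run made earlier |  |
| autumn | 0.10 M | 1 equiv | run made earlier |  |
| ash | 0.050 M (fed, over 1.0 h) | 1.00 equiv | all else is in the flask from the start; the feed brings no volume worth counting | 80 min |
| maple | 0.050 M (in portions, 5, over 1.0 h) | 1.00 equiv | first portion at the start, last at 1.0 h | 80 min |
| oak | 0.050 M | 1.00 equiv | everything together at the start | 80 min |
| larch | 0.050 M | 1.00 equiv (fed, over 1.0 h) | all else is in the flask from the start; the feed brings no volume worth counting | 80 min |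

- spring (time / min: target / %): 4.00: 0; 8.00: 1.3; 15.0: 4.4; 25.0: 7.0; 50.0: 16.2
- autumn (time / min: target / %): 3.00: 0.8; 6.00: 2.5; 10.0: 3.9; 12.0: 5.7; 15.0: 6.6

(standard deviation of a reading: 0.5 percentage points)

- the flask with the highest amount of target, in percent of the substrate charged ("all alike" if they lie within 1.5 percentage points) (ash / maple / oak / larch / all alike)
- final target, as a percentage of the substrate charged, in ash
- final target, as a percentage of the substrate charged, in maple
- final target, as a percentage of the substrate charged, in oak
- final target, as a percentage of the substrate charged, in larch



Lay a straight line through the last two spring readings. Its slope is 0.00368 min⁻¹; call it the percent clock, the fraction of the charge turned into target per minute once the induction period is over. It is a reading and carries their scatter. The line meets zero at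

lag = 5.98 min

For oak, then:

clock × (time − lag) = 27.2%

But that line runs 30.0 min beyond the last reading, and you cannot see whether it bends. With half the slope over that stretch, oak gets 21.7%. I take the middle, 24.5%.

In ash and maple the substrate arrives on average 30.0 min after the start, so its mean age at the end is 50.0 min:

clock × (age − lag) = 16.2%

Yet less of the charge has entered these flasks while the addition runs, and the clock may run slower. The autumn run, at twice the concentration of substrate and reagent together, has a slope of 0.00483 min⁻¹ from its first reading to its last, which gives an order of

m = 0.393

On average 62.5% of the charge is in, so that order gives a slower clock and an estimate of 13.5%. I take ash and maple at 14.8%.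

Larch resists this. Its substrate is in the flask from the start, and the earlier runs moved substrate and reagent together, so I bracket it between ash and oak as a guess. Oak's lower estimate still stands above the higher estimate for ash by 5.5 percentage points, so I put oak first, provided that larch, with its reagent held back, stays below oak.

The forecast gave oak as highest, with 17% for ash, 17.5% for maple, 24.5% for oak and 16.5% for larch, and judged that “larch is the least certain”.

The flasks give 22.8% in oak, 15.6% in ash, 15.3% in maple and 17.7% in larch, so oak stands highest. At 80.0 min, maple holds 22.0% of intermediate B against 13.1% in oak. The clock at the mean age gave 16.2%, which is 0.60 points above ash and 0.90 points above maple.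

    substrate ⇌ intermediate B (K = 0.880, k = 0.00270 s⁻¹)
    substrate → intermediate A (k = 4.60 × 10⁻⁴ s⁻¹)
    reagent + intermediate B ⇌ intermediate C (K = 26.0 L mol⁻¹, k = 0.00200 L mol⁻¹ s⁻¹)
    intermediate A → side product (k = 6.10 × 10⁻⁴ s⁻¹)
    reagent + intermediate A → target (k = 0.0100 L mol⁻¹ s⁻¹)

Now take oak's recipe at 0.12 M of substrate, the equivalents held. With the order m the clock goes to 0.00519 min⁻¹, a factor of 1.41, and that factor on oak's result gives an estimate of 32.1%. The computed flask gives 32.5%.

The readings were generated by integration for an exercise, noise included.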